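Target is the product we have to place at 15 d, counted with all its forms, free or not, and we want to bound the ratio of isomer of the product A to it.

| flask | substrate | remark | time |
|---|---|---|---|
| larch | 0.16 M | the very flask that is asked about, followed so far |  |
| cedar | 0.080 M | run made earlier |  |
| flask | 0.16 M |  | 15 d |

larch run (percent of the substrate charged)

| time / h | isomer of the product A / % | target / % | substrate / % |
|---|---|---|---|
| 2.50 | 0.5 | 3.8 | 96.0 |
| 6.00 | 0.9 | 6.1 | 90.9 |
| 12.0 | 2.2 | 11.8 | 82.9 |
| 20.0 | 4.5 | 17.3 | 72.8 |
| 25.0 | 4.2 | 21.2 | 66.3 |
| 30.0 | 5.5 | 24.7 | 60.2 |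
| 40.0 | 5.3 | 30.6 | 52.8 |

cedar run (percent of the substrate charged)

| time / d | isomer of the product A / % | target / % | substrate / % |
|---|---|---|---|
| 0.833 | 4.4 | 16.9 | 72.2 |
| 2.50 | 7.5 | 33.9 | 38.8 |
| 4.00 | 8.9 | 43.8 | 23.2 |
| 6.00 | 10.0 | 49.8 | 11.7 |
| 10.0 | 8.2 | 49.3 | 4.7 |
| 12.0 | 7.1 | 46.4 | 3.5 |
| 15.0 | 7.2 | 40.9 | 4.0 |

(each reading ± 0.5 percentage points)

- a reading or a percentage of target counts all its forms, free or not

- ratio of isomer of the product A to target at 1.0 h
- ratio of isomer of the product A to target at 15 d
- which of isomer of the product A and target there is more of at 15 d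

The early ratio in larch climbs from 0.132 at 2.50 h to 0.186 at 12.0 h, so we put the ratio at 1.0 h below the first of these readings, which are poor ones at this scatter.

For 15 d, we bound the ratio from above by supposing first-order steps throughout. Fractions of the charge would then not depend on the charge, and the flask would repeat cedar, giving the ratio read there at 15.0 d, 0.176. But cedar's target falls from 49.3% at 10.0 d to 46.4% at 12.0 d and 40.9% at 15.0 d, faster per day in the later stretch, though each of these readings carries a scatter of 0.5 percentage points. A first-order fall would slow, so we read this fall as nearer to zero-order: a fixed amount per day.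

A fixed amount is a smaller fraction of a larger charge. For the bound from below we therefore multiply cedar's fractions by the charge ratio 0.500. If isomer of the product A shrinks so and target takes up the remainder of the charge, the ratio is 0.0373. If the part of the charge that is not target shrinks so, target is 70.5% and we get the charge-scaled ratio 0.0511. This tighter bound is our own estimate.

The forecast gave 0.18 at 1.0 h, above our early limit, and 0.18 at 15 d, on the upper bound, with target ahead, seeing “no clear concentration effect”.

The flask gives 0.0654 and 0.0600, with target at 67.6%, of which crystals are 65.2%, and isomer of the product A at 4.05%.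

    substrate ⇌ target (K = 1.70, k = 0.0120 h⁻¹)
    target ⇌ isomer of the product A (K = 1.30, k = 0.0260 h⁻¹)
    isomer of the product A ⇌ isomer of the product B (K = 1.40, k = 0.500 h⁻¹)
    isomer of the product B ⇌ substrate (k = 0.00150 h⁻¹)
    crystals ⇌ target, rate k5*(cs5 - [target]) while solid is left; crystals form when [target] > cs5 (solubility = 3.90 mM, k = 0.920 h⁻¹)
    target → over-reaction product (k = 0.0220 h⁻¹)

At 15 d the flask's ratio lies above 0.0511 and below 0.176. The neighbour differs in its charge of 0.27 M, which makes the charge ratio 0.296. The same reckoning gives target 82.5% and a charge-scaled ratio of 0.0259. At 15 d the neighbour holds target 78.5%, of which crystals are 77.1%, and isomer of the product A 2.86%, a ratio of 0.0364.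

The readings stem from a simulated flask with constants of no real substance, noise included.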